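**Retrosynthetic overview**
- 20 ⇐ thiolate tris-O-demethylation, double ortho-lithiation/formylation, and equatorial methyl addition to the C4 ketone of 16; the arene is bought as 2,4,6-trimethoxybenzaldehyde.
- 16 ⇐ hydrogenation (sets C1) and cuprate 1,6-addition (sets the benzylic carbon) on arylidene dienone 14, itself from vinylogous aldol condensation of bicyclic enone 11 with 12.
- 11 ⇐ acyclic keto-enal 8: ring B (C5–C10 bond, quaternary C10) and ring A (C2–C3 bond) close in one amine-mediated Michael/aldol-condensation domino.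
- 8 ⇐ geranyl acetate: Shi epoxidation (source of C7), copper-catalysed Grignard opening with a 3-oxobutyl unit (makes the C11 alcohol), MnO2.
- Ring order: B then A in the same flask; the aromatic ring is never built.

Assumption: positions are given in eudesmane numbering (C1–C15 for the bicyclic core); the L-fructose-type enantiomer of the Shi ketone (made from L-sorbose) is taken as an available catalyst.

**Step 1**
Reactants: 1 geranyl acetate
Product: 3 (2E)-5-[(2S)-3,3-dimethyloxiran-2-yl]-3-methylpent-2-en-1-ol, via epoxy acetate 2 (not isolated)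
Conditions: ent-Shi ketone (0.3 equiv), Oxone (2KHSO5·KHSO4·K2SO4), K2CO3, MeCN/dimethoxymethane/aq. Na2B4O7 buffer, 0 °C; then MeOH, rt
Reagents that add atoms: potassium peroxymonosulfate (KHSO5), [K+].[O-]S(=O)(=O)OO
Why: Shi asymmetric epoxidation (chiral dioxirane, spiro transition state) attacks only the electron-rich 6,7-alkene because the allylic acetate deactivates the 2,3-alkene, the L-fructose-type catalyst gives the (S)-epoxide that becomes C7, and the K2CO3 already present cleaves the acetate by transesterification once MeOH is added.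

**Step 2**
Reactants: 3 (2E)-5-[(2S)-3,3-dimethyloxiran-2-yl]-3-methylpent-2-en-1-ol; 4 2-(2-bromoethyl)-2-methyl-1,3-dioxolane
Product: 7 (5S,8E)-10-hydroxy-5-(2-hydroxypropan-2-yl)-8-methyldec-8-en-2-one, via Grignard reagent 5 (not isolated), via ketal diol 6 (not isolated)
Conditions: 4 (3.5 equiv), Mg, THF, 30 °C; then 3, CuBr·SMe2 (10 mol%), −30 °C to rt; then 0.5 M HCl, THF, rt
Reagents that add atoms: water, O
Why: Copper-catalysed Grignard opening of the trisubstituted epoxide at its less substituted carbon (SN2, inversion) sets C7 and frees the tertiary C11 alcohol in one event, and the mild acid stage hydrolyses the dioxolane to the methyl ketone.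

**Step 3**
Reactants: 7 (5S,8E)-10-hydroxy-5-(2-hydroxypropan-2-yl)-8-methyldec-8-en-2-one
Product: 8 (2E,6S)-6-(2-hydroxypropan-2-yl)-3-methyl-9-oxodec-2-enal
Conditions: MnO2 (15 equiv), CH2Cl2, rt
Reagents that add atoms: none
Why: MnO2 allylic oxidation is selective for the primary allylic alcohol and leaves the ketone and tertiary alcohol alone; the alkene geometry is of no later consequence because C10 becomes sp3.

**Step 4**
Reactants: 8 (2E,6S)-6-(2-hydroxypropan-2-yl)-3-methyl-9-oxodec-2-enal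
Product: 11 (4aR,7S,8aS)-7-(2-hydroxypropan-2-yl)-4a-methyl-4a,5,6,7,8,8a-hexahydronaphthalen-1(4H)-one, via Michael adduct 9 (not isolated), via aldol adduct 10 (not isolated)
Conditions: pyrrolidine (0.3 equiv), AcOH (0.3 equiv), toluene (0.05 M), 60 °C
Reagents that add atoms: none
Why: Proposed new method: pyrrolidine turns the enal into an iminium ion and the ketone into its more substituted enamine, so C5 attacks the β,β-disubstituted carbon C10 in a 6-exo Michael addition (the only ring size open to either enamine) that closes ring B and creates the quaternary centre through a chair with the C7 side chain equatorial and the enamine and iminium branches both equatorial (methyl axial), which gives the C5/C7/C10 relationship of the target with trans-fusion also favoured at the epimerisable C5; the released aldehyde then condenses with the ketone methyl group (the only six-membered aldol) to close ring A as the enone; the closest known chemistry is the amine-catalysed Robinson annulation (Michael then aldol condensation) and iminium-catalysed Michael additions to β,β-disubstituted enals.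

**Step 5**
Reactants: 11 (4aR,7S,8aS)-7-(2-hydroxypropan-2-yl)-4a-methyl-4a,5,6,7,8,8a-hexahydronaphthalen-1(4H)-one; 12 2,4,6-trimethoxybenzaldehyde
Product: 14 (4E,4aS,7S,8aS)-7-(2-hydroxypropan-2-yl)-4a-methyl-4-[(2,4,6-trimethoxyphenyl)methylidene]-4a,5,6,7,8,8a-hexahydronaphthalen-1(4H)-one, via vinylogous aldol adduct 13 (not isolated)
Conditions: KOH, MeOH, 50 °C
Reagents that add atoms: none
Why: Vinylogous (γ) Claisen–Schmidt condensation: the adduct at the blocked α′ carbon C5 cannot dehydrate and reverts, so the extended dienolate condenses at C1 to the fully conjugated dienone, with the aryl group anti to the quaternary C10 (E) to avoid allylic strain.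

**Step 6**
Reactants: 14 (4E,4aS,7S,8aS)-7-(2-hydroxypropan-2-yl)-4a-methyl-4-[(2,4,6-trimethoxyphenyl)methylidene]-4a,5,6,7,8,8a-hexahydronaphthalen-1(4H)-one
Product: 15 (4aS,7S,8aS)-7-(2-hydroxypropan-2-yl)-4a-methyl-4-[(1S)-3-methyl-1-(2,4,6-trimethoxyphenyl)butyl]-4a,5,6,7,8,8a-hexahydronaphthalen-1(2H)-one
Conditions: i-BuMgBr (5 equiv), CuBr·SMe2 (2.5 equiv), THF, −78 to −20 °C; then AcOH, −78 °C
Reagents that add atoms: isobutylmagnesium bromide, CC(C)C[Mg]Br
Why: Organocuprate 1,6-conjugate addition to the 2,4-dienone, in which the axial C10 methyl shields one face of the exocyclic C1=C bond so that isobutyl enters anti to it and fixes the benzylic centre as S; kinetic protonation of the dienolate at C3 leaves the C1=C2 alkene.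

**Step 7**
Reactants: 15 (4aS,7S,8aS)-7-(2-hydroxypropan-2-yl)-4a-methyl-4-[(1S)-3-methyl-1-(2,4,6-trimethoxyphenyl)butyl]-4a,5,6,7,8,8a-hexahydronaphthalen-1(2H)-one
Product: 16 (4R,4aR,7S,8aS)-7-(2-hydroxypropan-2-yl)-4a-methyl-4-[(1S)-3-methyl-1-(2,4,6-trimethoxyphenyl)butyl]octahydronaphthalen-1(2H)-one
Conditions: H2 (4 bar), Pd/C, EtOAc, rt
Reagents that add atoms: none
Why: Heterogeneous hydrogenation delivers hydrogen to C1 from the face opposite the angular methyl, so the side chain ends equatorial and cis to that methyl (C1 R), and the ring fusion stays trans.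

**Step 8**
Reactants: 16 (4R,4aR,7S,8aS)-7-(2-hydroxypropan-2-yl)-4a-methyl-4-[(1S)-3-methyl-1-(2,4,6-trimethoxyphenyl)butyl]octahydronaphthalen-1(2H)-one
Product: 17 (1R,4R,4aR,7S,8aS)-7-(2-hydroxypropan-2-yl)-1,4a-dimethyl-4-[(1S)-3-methyl-1-(2,4,6-trimethoxyphenyl)butyl]decahydronaphthalen-1-ol
Conditions: MeLi (3.5 equiv), CeCl3, THF, −78 °C
Reagents that add atoms: methyllithium, [Li]C
Why: Organocerium 1,2-addition without enolisation, in which axial approach is blocked by the syn-axial C10 methyl so methyl enters equatorially and the new tertiary alcohol is axial and cis to the angular methyl (C4 R).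

**Step 9**
Reactants: 17 (1R,4R,4aR,7S,8aS)-7-(2-hydroxypropan-2-yl)-1,4a-dimethyl-4-[(1S)-3-methyl-1-(2,4,6-trimethoxyphenyl)butyl]decahydronaphthalen-1-ol
Product: 19 2,4,6-trimethoxy-5-{(1S)-1-[(1R,4R,4aS,6S,8aR)-4-hydroxy-6-(2-hydroxypropan-2-yl)-4,8a-dimethyldecahydronaphthalen-1-yl]-3-methylbutyl}benzene-1,3-dicarbaldehyde, via lithium hemiaminal 18 (not isolated)
Conditions: n-BuLi (3.3 equiv), TMEDA, THF, 0 °C; DMF (1.1 equiv), −78 °C; n-BuLi (1.5 equiv), 0 °C; DMF (excess); aq. HCl
Reagents that add atoms: N,N-dimethylformamide, CN(C)C=O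
Why: Directed ortho-metalation at the two ring positions that each lie between two methoxy groups, with the first formyl group kept masked as its lithium α-amino alkoxide while the second position is lithiated and formylated; the two tertiary alkoxides are inert and no stereocentre is touched.

**Step 10**
Reactants: 19 2,4,6-trimethoxy-5-{(1S)-1-[(1R,4R,4aS,6S,8aR)-4-hydroxy-6-(2-hydroxypropan-2-yl)-4,8a-dimethyldecahydronaphthalen-1-yl]-3-methylbutyl}benzene-1,3-dicarbaldehyde
Product: 20 2,4,6-trihydroxy-5-{(1S)-1-[(1R,4R,4aS,6S,8aR)-4-hydroxy-6-(2-hydroxypropan-2-yl)-4,8a-dimethyldecahydronaphthalen-1-yl]-3-methylbutyl}benzene-1,3-dicarbaldehyde (CNP0409870.4)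
Conditions: NaSEt (10 equiv), DMF, 120 °C; then aq. HCl
Reagents that add atoms: none
Why: SN2 demethylation by thiolate of aryl methyl ethers that are each activated by an ortho formyl group, under basic conditions that spare both tertiary alcohols and all stereocentres.

**Compound list**
1 | geranyl acetate, (2E)-3,7-dimethylocta-2,6-dien-1-yl acetate | CC(=O)OC/C=C(\C)CCC=C(C)C | starting material
2 | (2E)-5-[(2S)-3,3-dimethyloxiran-2-yl]-3-methylpent-2-en-1-yl acetate | CC(=O)OC/C=C(\C)CC[C@@H]1OC1(C)C | intermediate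
3 | (2E)-5-[(2S)-3,3-dimethyloxiran-2-yl]-3-methylpent-2-en-1-ol | OC/C=C(\C)CC[C@@H]1OC1(C)C | intermediate
4 | 2-(2-bromoethyl)-2-methyl-1,3-dioxolane | CC1(CCBr)OCCO1 | starting material
5 | [2-(2-methyl-1,3-dioxolan-2-yl)ethyl]magnesium bromide | CC1(CC[Mg]Br)OCCO1 | intermediate
6 | (2E,6S)-6-(2-hydroxypropan-2-yl)-3-methyl-8-(2-methyl-1,3-dioxolan-2-yl)oct-2-en-1-ol | OC/C=C(\C)CC[C@@H](CCC1(C)OCCO1)C(C)(C)O | intermediate
7 | (5S,8E)-10-hydroxy-5-(2-hydroxypropan-2-yl)-8-methyldec-8-en-2-one | OC/C=C(\C)CC[C@@H](CCC(C)=O)C(C)(C)O | intermediate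
8 | (2E,6S)-6-(2-hydroxypropan-2-yl)-3-methyl-9-oxodec-2-enal | O=C/C=C(\C)CC[C@@H](CCC(C)=O)C(C)(C)O | intermediate
9 | 2-[(1R,2S,4S)-2-acetyl-4-(2-hydroxypropan-2-yl)-1-methylcyclohexyl]acetaldehyde | CC(=O)[C@H]1C[C@@H](C(C)(C)O)CC[C@]1(C)CC=O | intermediate
10 | (4aR,7S,8aS)-3-hydroxy-7-(2-hydroxypropan-2-yl)-4a-methyloctahydronaphthalen-1(2H)-one (both C3 epimers) | OC1CC(=O)[C@H]2C[C@@H](C(C)(C)O)CC[C@]2(C)C1 | intermediate
11 | (4aR,7S,8aS)-7-(2-hydroxypropan-2-yl)-4a-methyl-4a,5,6,7,8,8a-hexahydronaphthalen-1(4H)-one | C1C=CC(=O)[C@H]2C[C@@H](C(C)(C)O)CC[C@]12C | intermediate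
12 | 2,4,6-trimethoxybenzaldehyde | COc1cc(OC)c(C=O)c(OC)c1 | starting material
13 | (4aR,7S,8aS)-4-[hydroxy(2,4,6-trimethoxyphenyl)methyl]-7-(2-hydroxypropan-2-yl)-4a-methyl-4a,5,6,7,8,8a-hexahydronaphthalen-1(4H)-one (epimers at C4 and at the carbinol) | COc1cc(OC)c(C(O)C2C=CC(=O)[C@H]3C[C@@H](C(C)(C)O)CC[C@]23C)c(OC)c1 | intermediate
14 | (4E,4aS,7S,8aS)-7-(2-hydroxypropan-2-yl)-4a-methyl-4-[(2,4,6-trimethoxyphenyl)methylidene]-4a,5,6,7,8,8a-hexahydronaphthalen-1(4H)-one | COc1cc(OC)c(/C=C2\C=CC(=O)[C@H]3C[C@@H](C(C)(C)O)CC[C@]23C)c(OC)c1 | intermediate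
15 | (4aS,7S,8aS)-7-(2-hydroxypropan-2-yl)-4a-methyl-4-[(1S)-3-methyl-1-(2,4,6-trimethoxyphenyl)butyl]-4a,5,6,7,8,8a-hexahydronaphthalen-1(2H)-one | CC(C)C[C@H](c1c(OC)cc(OC)cc1OC)C1=CCC(=O)[C@H]2C[C@@H](C(C)(C)O)CC[C@]12C | intermediate
16 | (4R,4aR,7S,8aS)-7-(2-hydroxypropan-2-yl)-4a-methyl-4-[(1S)-3-methyl-1-(2,4,6-trimethoxyphenyl)butyl]octahydronaphthalen-1(2H)-one | CC(C)C[C@H](c1c(OC)cc(OC)cc1OC)[C@H]1CCC(=O)[C@H]2C[C@@H](C(C)(C)O)CC[C@]12C | intermediate
17 | (1R,4R,4aR,7S,8aS)-7-(2-hydroxypropan-2-yl)-1,4a-dimethyl-4-[(1S)-3-methyl-1-(2,4,6-trimethoxyphenyl)butyl]decahydronaphthalen-1-ol | CC(C)C[C@H](c1c(OC)cc(OC)cc1OC)[C@H]1CC[C@@](C)(O)[C@H]2C[C@@H](C(C)(C)O)CC[C@]12C | intermediate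
18 | trilithium salt of the mono-formyl stage: aryl CH(OLi)NMe2 hemiaminal with both tertiary alkoxides (hemiaminal carbon unassigned) | [Li+].[Li+].[Li+].CC(C)C[C@H](c1c(OC)cc(OC)c(C([O-])N(C)C)c1OC)[C@H]1CC[C@@](C)([O-])[C@H]2C[C@@H](C(C)(C)[O-])CC[C@]12C | intermediate
19 | 2,4,6-trimethoxy-5-{(1S)-1-[(1R,4R,4aS,6S,8aR)-4-hydroxy-6-(2-hydroxypropan-2-yl)-4,8a-dimethyldecahydronaphthalen-1-yl]-3-methylbutyl}benzene-1,3-dicarbaldehyde | CC(C)C[C@H](c1c(OC)c(C=O)c(OC)c(C=O)c1OC)[C@H]1CC[C@@](C)(O)[C@H]2C[C@@H](C(C)(C)O)CC[C@]12C | intermediate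
20 | 2,4,6-trihydroxy-5-{(1S)-1-[(1R,4R,4aS,6S,8aR)-4-hydroxy-6-(2-hydroxypropan-2-yl)-4,8a-dimethyldecahydronaphthalen-1-yl]-3-methylbutyl}benzene-1,3-dicarbaldehyde | CC(C)C[C@H](c1c(O)c(C=O)c(O)c(C=O)c1O)[C@H]1CC[C@@](C)(O)[C@H]2C[C@@H](C(C)(C)O)CC[C@]12C | target

**Step count and risks**
Total steps: 10. Longest linear sequence: 10 steps (from geranyl acetate 1).

The three steps most likely to fail are 4, 5 and 6.

Step 4. The iminium carbon is β,β-disubstituted, so the Michael addition may be slow, and the C7/C10 selectivity rests only on a chair preference. The fallback leaves the route at 7 and makes the quaternary centre with a stronger electrophile. Methyl chloroformate and pyridine give methyl (2E,6S)-6-(2-hydroxypropan-2-yl)-3-methyl-9-oxodec-2-en-1-yl carbonate F1. Pd(PPh3)4 with pyrrolidine then joins the ketone enamine to the π-allyl palladium complex at its tertiary end (intramolecular Tsuji–Trost α-allylation, six-membered ring only) to give 1-[(1S,2R,5S)-2-ethenyl-5-(2-hydroxypropan-2-yl)-2-methylcyclohexyl]ethan-1-one F2. Aldehyde-selective Wacker oxidation of the vinyl group (PdCl2(MeCN)2, CuCl2, AgNO2, O2, t-BuOH/MeNO2) gives 9, now isolated, and KOH/MeOH closes ring A so that the route is rejoined at 11.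

Step 5. The γ-carbon C1 is neopentylic and the aldehyde is hindered and electron-rich, so base-mediated condensation may stall or go to the α-carbon. The fallback sets out from 11. TMSOTf and Et3N give trimethyl{[(4aR,7S,8aS)-4a-methyl-7-{2-[(trimethylsilyl)oxy]propan-2-yl}-4a,5,6,7,8,8a-hexahydronaphthalen-1-yl]oxy}silane F3. Aldehyde 12 with BF3·OEt2 at −78 °C then adds at the γ-terminus (vinylogous Mukaiyama aldol) to give 13 after aqueous work-up, and TsOH in toluene dehydrates it, returning to the route at 14.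

Step 6. The benzylic carbon is flanked by a di-ortho-substituted aryl ring and a neopentylic ring carbon, so cuprate transfer may be slow or go 1,4. The fallback sets out from 14. BF3·OEt2 and trimethyl(2-methylallyl)silane effect a Hosomi–Sakurai 1,6-addition: the Lewis-acid-bound dienone is an extended benzylic cation stabilised by the trimethoxyphenyl ring, so the allylsilane attacks the benzylic carbon, again anti to the angular methyl. This gives (4aS,7S,8aS)-7-(2-hydroxypropan-2-yl)-4a-methyl-4-[(1S)-3-methyl-1-(2,4,6-trimethoxyphenyl)but-3-en-1-yl]-4a,5,6,7,8,8a-hexahydronaphthalen-1(2H)-one F4. The hydrogenation conditions of step 7 then saturate both alkenes and the route is rejoined at 16.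

**Further compounds**
F1 | step 4 | methyl (2E,6S)-6-(2-hydroxypropan-2-yl)-3-methyl-9-oxodec-2-en-1-yl carbonate | COC(=O)OC/C=C(\C)CC[C@@H](CCC(C)=O)C(C)(C)O
F2 | step 4 | 1-[(1S,2R,5S)-2-ethenyl-5-(2-hydroxypropan-2-yl)-2-methylcyclohexyl]ethan-1-one | CC(=O)[C@H]1C[C@@H](C(C)(C)O)CC[C@]1(C)C=C
F3 | step 5 | trimethyl{[(4aR,7S,8aS)-4a-methyl-7-{2-[(trimethylsilyl)oxy]propan-2-yl}-4a,5,6,7,8,8a-hexahydronaphthalen-1-yl]oxy}silane | C1=CC=C(O[Si](C)(C)C)[C@H]2C[C@@H](C(C)(C)O[Si](C)(C)C)CC[C@]12C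
F4 | step 6 | (4aS,7S,8aS)-7-(2-hydroxypropan-2-yl)-4a-methyl-4-[(1S)-3-methyl-1-(2,4,6-trimethoxyphenyl)but-3-en-1-yl]-4a,5,6,7,8,8a-hexahydronaphthalen-1(2H)-one | CC(=C)C[C@H](c1c(OC)cc(OC)cc1OC)C1=CCC(=O)[C@H]2C[C@@H](C(C)(C)O)CC[C@]12C
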